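**Plan**
The target is a single 29-membered ring (ring O, carbonyl C1, methylenes C2–C28, C28 on oxygen) with no stereocentre, so no stereocontrol is needed.
The retrosynthesis cuts first the ring bond C24–C25 (sp3–sp3), then the ester bond O–C28, then the chain bond C16–C17.
The enabling feature is that the ring oxygen is separated from C25 by exactly four CH2 groups (C28–C25). This maps onto a 4-bromobutyl ester whose CH2Br carbon is C25, while C24 is the terminal carbon of a vinyl group (C23=C24) that anti-Markovnikov hydroboration turns into a primary alkylborane.
Forward: a C8 Grignard reagent and a C16 ω-bromo acid are joined to the C24 ω-alkenoic acid, which is O-alkylated to the 4-bromobutyl ester. A one-pot hydroboration/intramolecular alkyl–alkyl Suzuki–Miyaura coupling then closes the ring directly at the saturated oxidation level.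
The two helper groups (boron on C24, bromine on C25) are both lost in the ring-closing event, so nothing has to be removed afterwards.

Key step: step 3

**Route**

Step 1
Reactants: 1 16-bromohexadecanoic acid; 2 8-bromooct-1-ene
Product: 5 tetracos-23-enoic acid, via oct-7-en-1-ylmagnesium bromide 3 (not isolated), via chloromagnesium 16-bromohexadecanoate 4 (not isolated)
Conditions: 2, Mg turnings, THF, rt → 40 °C; separately 1, MeMgCl (1.0 equiv), THF, −20 °C; then the Grignard solution (1.6 equiv), Li2CuCl4 (3 mol%), THF, −20 °C → rt; aq. HCl work-up
Reagents that add atoms: none
Why: In a copper-catalysed Kumada-type sp3–sp3 cross-coupling, a primary alkyl Grignard reagent should displace the primary bromide much faster than it adds to the pre-formed halomagnesium carboxylate, so the ω-bromo acid needs no protection, and the oct-7-enyl chain is too long to cyclise during Grignard formation; no stereocentre is formed.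

Step 2
Reactants: 5 tetracos-23-enoic acid; 6 1,4-dibromobutane
Product: 8 4-bromobutyl tetracos-23-enoate, via potassium tetracos-23-enoate 7 (not isolated)
Conditions: K2CO3 (1.5 equiv), 6 (6 equiv), DMF, 50 °C
Reagents that add atoms: none
Why: Carboxylate O-alkylation (SN2) with a large excess of the symmetrical dibromide should stop at the mono-ester and leave one primary C–Br bond, the terminal alkene being inert under these conditions.

Step 3
Reactants: 8 4-bromobutyl tetracos-23-enoate
Product: 10 octacosanolide (1-oxacyclononacosan-2-one), via 4-bromobutyl 24-(9-borabicyclo[3.3.1]nonan-9-yl)tetracosanoate 9 (not isolated)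
Conditions: 9-BBN (9-borabicyclo[3.3.1]nonane, 0.5 M in THF, 1.1 equiv), THF, 0 °C → rt; then syringe-pump addition over about 20 h to Pd(OAc)2 (15 mol%), PCy3 (30 mol%), K3PO4·H2O (3 equiv), THF, rt → 40 °C, final concentration about 2 mM
Reagents that add atoms: none
Why: Proposed new method: 9-BBN should add across the monosubstituted C23=C24 alkene with boron on terminal C24, leaving ester and primary bromide untouched; the base-activated B-alkyl borate then transmetalates onto the alkylpalladium bromide formed by SN2-type oxidative addition of zerovalent palladium/PCy3 into the C25–Br bond of the same molecule, and reductive elimination from the dialkylpalladium chelate forms the C24–C25 sp3–sp3 bond. The closest known reaction types are the intermolecular Pd/PCy3 B-alkyl Suzuki–Miyaura coupling of primary alkyl bromides bearing β-hydrogens with alkyl-9-BBN reagents, and B-alkyl Suzuki–Miyaura macrocyclisations onto vinyl or aryl halides; the untested part is their combination as an alkyl–alkyl macrocyclisation. The only ring, the 29-membered lactone, is closed end to end (head-to-tail macrocyclisation of a bifunctional chain; no Baldwin preference applies at this size), and no stereocentre is created. The step needs ring closure to win over oligomerisation and over β-hydride elimination of the alkylpalladium bromide: pseudo-high dilution and the strain-free, flexible 28-carbon chain favour closure, and the bulky electron-rich PCy3 ligand should keep the alkylpalladium bromide alive long enough for the slower intramolecular transmetalation. Regiochemistry is fixed because each terminus has a single reactive site, one terminal alkene and one primary bromide.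

**Compound list**
1 | 16-bromohexadecanoic acid | OC(=O)CCCCCCCCCCCCCCCBr | starting material
2 | 8-bromooct-1-ene | C=CCCCCCCBr | starting material
3 | oct-7-en-1-ylmagnesium bromide | C=CCCCCCC[Mg]Br | intermediate (not isolated)
4 | chloromagnesium 16-bromohexadecanoate | BrCCCCCCCCCCCCCCCC(=O)O[Mg]Cl | intermediate (not isolated)
5 | tetracos-23-enoic acid | C=CCCCCCCCCCCCCCCCCCCCCCC(=O)O | intermediate
6 | 1,4-dibromobutane | BrCCCCBr | starting material
7 | potassium tetracos-23-enoate | C=CCCCCCCCCCCCCCCCCCCCCCC(=O)[O-].[K+] | intermediate (not isolated)
8 | 4-bromobutyl tetracos-23-enoate | C=CCCCCCCCCCCCCCCCCCCCCCC(=O)OCCCCBr | intermediate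
9 | 4-bromobutyl 24-(9-borabicyclo[3.3.1]nonan-9-yl)tetracosanoate | BrCCCCOC(=O)CCCCCCCCCCCCCCCCCCCCCCCB1C2CCCC1CCC2 | intermediate (not isolated)
10 | octacosanolide (1-oxacyclononacosan-2-one) | O=C1CCCCCCCCCCCCCCCCCCCCCCCCCCCO1 | target

**Summary**
Total step count: 3
Longest linear sequence: 3 steps (1 → 5 → 8 → 10)

**Steps most likely to fail**

Step 3 (proposed new method). The slow macrocyclic transmetalation may lose out to β-hydride elimination or protodeboronation at the two chain ends, or to intermolecular coupling (oligomerisation). The fallback sets out from 5 and returns to the route at 10, using known chemistry only. Acid 5 is esterified with but-3-en-1-ol (DCC, DMAP, CH2Cl2) to but-3-en-1-yl tetracos-23-enoate F1. Ring-closing olefin metathesis of F1 with the second-generation Grubbs catalyst (H2IMes)(PCy3)Cl2Ru=CHPh in refluxing CH2Cl2 at about 1 mM should close the same C24/C25 junction as an alkene, giving octacos-24-en-28-olide F2 as an E/Z mixture. Hydrogenation of F2 (H2, Pd/C, EtOAc, rt) should then give 10.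

Step 1. The coupling may stall through precipitation of the halomagnesium carboxylate, or be eroded by homo-coupling and halogen–magnesium exchange. The fallback sets out from 1 and returns at 5. Acid 1 is converted by Fischer esterification (MeOH, cat. H2SO4, reflux) into methyl 16-bromohexadecanoate F3. Separately, mono-hydroboration of excess octa-1,7-diene with 9-BBN in THF, followed by removal of the surplus diene in vacuo, gives 9-(oct-7-en-1-yl)-9-borabicyclo[3.3.1]nonane F4. Intermolecular alkyl–alkyl Suzuki–Miyaura coupling of F3 with F4 (Pd(OAc)2, PCy3, K3PO4·H2O, THF, rt) should give methyl tetracos-23-enoate F5. Saponification of F5 (LiOH, THF/H2O, then aq. HCl) gives 5.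

Step 2. A second alkylation of the product by the carboxylate (over-alkylation at the remaining C–Br bond) may occur, or the sparingly soluble potassium soap may react incompletely. The fallback sets out from 5 and returns at 8. It replaces O-alkylation by O-acylation: 5 is converted with oxalyl chloride and catalytic DMF in CH2Cl2 into tetracos-23-enoyl chloride F6, which acylates 4-bromobutan-1-ol (pyridine, CH2Cl2, 0 °C) to give 8.

**Further compounds**
F1 | step 3 | but-3-en-1-yl tetracos-23-enoate | C=CCCCCCCCCCCCCCCCCCCCCCC(=O)OCCC=C
F2 | step 3 | octacos-24-en-28-olide (E/Z mixture) | O=C1CCCCCCCCCCCCCCCCCCCCCCC=CCCCO1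
F3 | step 1 | methyl 16-bromohexadecanoate | COC(=O)CCCCCCCCCCCCCCCBr
F4 | step 1 | 9-(oct-7-en-1-yl)-9-borabicyclo[3.3.1]nonane | C=CCCCCCCB1C2CCCC1CCC2
F5 | step 1 | methyl tetracos-23-enoate | C=CCCCCCCCCCCCCCCCCCCCCCC(=O)OC
F6 | step 2 | tetracos-23-enoyl chloride | C=CCCCCCCCCCCCCCCCCCCCCCC(=O)Cl
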